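| flask | free monomer | protic impurity | initiator | remark | time |
|---|---|---|---|---|---|
| north-west | 2 mM | 0.60 mM | 27 µM | run made earlier |  |
| north | 2 mM | 0.60 mM | 52 µM | run made earlier |  |
| south-east | 2 mM | 0.60 mM | 79 µM | run made earlier |  |
| blue | 2.0 mM | 0.600 mM | 100 µM |  | 5.0 min |
| violet | 2.0 mM | 0.600 mM | 30 µM |  | 5.0 min |

- north-west (time / min: monomer in chains / %, free monomer / %): 0.200: 1.6, 82.6; 0.417: 1.8, 74.3; 0.667: 2.1, 68.7; 1.33: 1.7, 68.1; 2.50: 6.1, 63.1
- north (time / min: monomer in chains / %, free monomer / %): 0.500: 1.8, 72.7; 1.00: 3.2, 70.3; 1.50: 7.1, 65.3; 2.00: 9.8, 57.3; 2.50: 13.5, 57.4
- south-east (time / min: monomer in chains / %, free monomer / %): 0.500: 2.7, 72.1; 1.00: 6.4, 64.8; 1.50: 8.4, 60.2; 2.00: 12.9, 57.0; 2.50: 16.5, 52.3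

(scatter of a reading: 1 percentage point)

- the average divides the monomer in chains by the number of chains begun, living and dead together
- steps under discussion: initiator -> spent initiator; free monomer + initiator -> living end + monomer in chains; free monomer + living end -> monomer in chains + living end; protic impurity + free monomer -> quenched substrate
- the earlier runs do not show the number of chains; that part of a forecast is a guess

- which of the two ends with the longer chains by the average number of monomer units in a chain (chains begun, living or dead) ("neither" if they lie within 10%) (blue / violet / neither)
- average number of monomer units in a chain (chains begun, living or dead) at the end, blue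
- average number of monomer units in a chain (chains begun, living or dead) at the end, violet

- With the rate constants hidden, I reckoned through a quantity the readings do show, the load: monomer in chains per initiator charged. It is a floor for the length, since chains begun are a part of the charged initiator.
- I turned c(protic impurity) first. By hand, its charge of 0.600 mM takes 30.0% of the free monomer into quenched substrate without making chains, and the north-west run at 1.33 min showed 30.2% missing. That left a pool of 1.40 mM.
- I turned c(initiator) next. By hand, if living ends scale with the charge, the load at one time stays the same from charge to charge while the pool holds. At 2.50 min the runs read 4.52, 5.19 and 4.18, with no trend in the charge, so I took a mean of 4.63 and a load rate s of 1.85 /min, lag included.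
- I turned the time last. By hand, the load grows as s·t until it meets the budget, pool/c(initiator). So I used the draw D, the share of the pool that growth at rate s takes in time t, 0.661 for blue; control passes from the clock to the pool as D crosses one.
- Violet's draw was 0.198, less than blue's, and both lay below one. Taking the pool's fall as pseudo-first-order, the load is the budget times 1 − exp(−D): 6.77 for blue and 8.40 for violet. With equal shares of initiator beginning chains, I committed to violet, longer by a ratio of 1.24.
- The forecast named lengths where I gave estimated loads, 10 for blue and 12 for violet, with violet longer since “it depletes monomer less”.
- The flask gave 13.9 for blue and 17.8 for violet, so violet ended longer, by a ratio of 1.28. In blue, 0.0585 mM of living end stood at 5.00 min from 100 µM of initiator charged. Carried to 50.0 min, the draw reads 6.61 in blue and 1.98 in violet, both past the crossing. The lengths there, 23.2 for blue and 70.1 for violet, stand at a ratio of 3.02, against 3.33 for the budgets.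

    initiator → spent initiator (k = 0.00410 /s)
    free monomer + initiator → living end + monomer in chains (k = 5.30 /M/s)
    free monomer + living end → monomer in chains + living end, rate k3*[living end]*[free monomer] (k = 60.0 /M/s)
    protic impurity + free monomer → quenched substrate (k = 39.0 /M/s)

- A flask like violet but with 0.12 mM of initiator has a draw of 0.794 and a load of 6.39, which scales violet's length to 13.6. The computed length is 13.1.

All runs are calculated for an exercise, noise included.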